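**Retrosynthetic overview**

- Numbering used: N–C1–C2–C3=C4, C5 ketone, C6, C7 (ring-fusion CH), C8, C15 (bearing the C16 methyl), C14, C13 (CHOAc), C12 (quaternary), C11–C10–C9–N. Ring A is the cyclohexane C7/C8/C15/C14/C13/C12, ring B the cyclopentanone C4–C7/C12, ring C the azonine.
- Feature: quaternary C12 lies in ring A between C13 and the fusion carbon C7 and para to the oxygenated C15, so C12 and C7 can both be drawn from a flat, prochiral 4,4-disubstituted cyclohexa-2,5-dienone whose carbonyl is C15.
- Disconnections: N–C1 (sulfonamide alkylation, ring C, last); C3–C4 (β-ketoester dianion aldol, with C3=C4 made by elimination inside ring C so that only the ring-cis E geometry can form); C13–O and C15–CH3 on the leftover enone; C6–C7 (desymmetrising Michael addition, ring B).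
- Ring order: ring A (Robinson annulation, then dehydrogenation to the dienone), ring B (key step), ring C (Mitsunobu closure), then acetylation and elimination.

Key step: step 6

Assumption: the quinine-derived thiourea is taken to select the enantiotopic C=C that leads to bicycle 17 as drawn; if the sense proves opposite, the quinidine-derived pseudoenantiomer is used with no other change. The ferrocenyl bisphosphine is defined as the enantiomer that delivers boron to the ring-B face of C13.

**Route**

Step 1
Reactants: 1 pent-4-enal; 2 tert-butyl bromoacetate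
Product: 5 tert-butyl 3-formylhex-5-enoate (racemic), via N-cyclohexyl aldimine 3 (not isolated), via alkylated aldimine 4 (not isolated)
Conditions: c-C6H11NH2, MgSO4, Et2O, 0 °C; LiN(i-Pr)2, THF, −78 °C; then 2, −78 → 0 °C; aq. oxalic acid, rt
Reagents that add atoms: none
Why: Stork–Dowd metalloenamine alkylation, in which the lithio-azaenolate of the aldimine is alkylated once at carbon by the reactive α-bromo ester and mild aqueous acid returns the α-branched aldehyde without touching the tert-butyl ester.

Step 2
Reactants: 5 tert-butyl 3-formylhex-5-enoate; 6 methyl vinyl ketone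
Product: 9 tert-butyl 2-(1-allyl-4-oxocyclohex-2-en-1-yl)acetate (racemic), via pyrrolidine enamine 7 (not isolated), via keto aldehyde 8 (not isolated)
Conditions: pyrrolidine (1.2 equiv), K2CO3, toluene, rt; 6, 0 °C → rt; then AcOH, NaOAc, H2O, 70 °C
Reagents that add atoms: none
Why: Stork enamine Robinson annulation, in which the enamine of the α-branched aldehyde adds to the enone to create the quaternary carbon (future C12) and buffered hydrolysis with aldol condensation closes ring A as the 4,4-disubstituted cyclohex-2-enone.

Step 3
Reactants: 9 tert-butyl 2-(1-allyl-4-oxocyclohex-2-en-1-yl)acetate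
Product: 10 2-(1-allyl-4-oxocyclohex-2-en-1-yl)acetic acid
Conditions: CF3CO2H, CH2Cl2, 0 °C → rt
Reagents that add atoms: none
Why: Acidolysis of the tert-butyl ester with loss of isobutene leaves the enone and the terminal alkene untouched.

Step 4
Reactants: 10 2-(1-allyl-4-oxocyclohex-2-en-1-yl)acetic acid; 11 Meldrum's acid; 12 allyl alcohol
Product: 14 allyl 4-(1-allyl-4-oxocyclohex-2-en-1-yl)-3-oxobutanoate, via acyl Meldrum's acid 13 (not isolated)
Conditions: 11, EDC·HCl, DMAP, CH2Cl2, 0 °C → rt; aq. KHSO4 wash; then 12 (5 equiv), toluene, 85 °C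
Reagents that add atoms: none
Why: Oikawa–Yonemitsu β-ketoester synthesis (C-acylation of Meldrum's acid, thermolysis to the acylketene, capture by allyl alcohol) builds C5–C6 and the ester under neutral conditions, so no metal enolate is ever present beside the ring-A enone.

Step 5
Reactants: 14 allyl 4-(1-allyl-4-oxocyclohex-2-en-1-yl)-3-oxobutanoate
Product: 16 allyl 4-(1-allyl-4-oxocyclohexa-2,5-dien-1-yl)-3-oxobutanoate (achiral), via bis(trimethylsilyl) enol ether 15 (not isolated)
Conditions: Et3N (3 equiv), then TMSOTf (2.3 equiv), CH2Cl2, −78 → 0 °C; solvent switch; Pd(OAc)2 (1.2 equiv), MeCN, rt; aq. NH4Cl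
Reagents that add atoms: none
Why: Saegusa–Ito dehydrogenation, in which the enone (no γ-hydrogen) can only give the 2-silyloxy-1,3-diene that Pd(OAc)2 oxidises at room temperature to the cross-conjugated dienone, while the electron-poor β-silyloxy enoate is inert and keeps the carbon acid masked until aqueous work-up; the step is run without heating because 4-allyl dienones are prone to sigmatropic allyl shifts.

Step 6
Reactants: 16 allyl 4-(1-allyl-4-oxocyclohexa-2,5-dien-1-yl)-3-oxobutanoate
Product: 17 cis-fused bicyclic enone β-keto allyl ester (C7–H and the C12 allyl group on the same face; drawn as the C5 enol)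
Conditions: 1-[3,5-bis(trifluoromethyl)phenyl]-3-[(8α,9S)-6′-methoxycinchonan-9-yl]thiourea (10 mol %), toluene (0.05 M), −20 °C
Reagents that add atoms: none
Why: The quinuclidine nitrogen deprotonates the β-ketoester at C6 while the thiourea hydrogen-bonds to the dienone carbonyl, and the bound enolate adds to C7, the β-carbon of one of the two enantiotopic enones, forming C6–C7. The closest known reaction type is the bifunctional amine–thiourea-catalysed desymmetrising intramolecular Michael addition of carbon acids to 4,4-disubstituted cyclohexa-2,5-dienones. Ring B closes in the 5-(enolexo)-exo-trig mode, which the ester makes possible by letting the enolate C=C lie outside the forming ring. C12 and C7 are set together by the catalyst's choice between the enantiotopic C=C bonds, and the cis fusion is fixed by the three-atom tether, which can reach only the face from which it hangs; C6 is labile and of no consequence. The step needs enantiotopic-group selectivity free of racemic background cyclisation, which is secured by keeping 16 base-free until the catalyst is added; a second Michael addition to the remaining C13=C14 enone cannot occur because it would form a four-membered ring.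

Step 7
Reactants: 17 cis-fused bicyclic enone β-keto allyl ester
Product: 19 C13 β-hydroxy ketone (C13–OH on the ring-B face and anti to the allyl group), via C13 pinacol boronate 18 (not isolated)
Conditions: CuCl (10 mol %), 1-[2-(diphenylphosphino)ferrocenyl]ethyldicyclohexylphosphine (Josiphos, 11 mol %) as the single enantiomer that gives 18, NaOt-Bu (1.2 equiv), B2pin2 (1.3 equiv), MeOH (3 equiv), THF, 0 °C → rt; then NaBO3·4H2O, THF/H2O, rt
Reagents that add atoms: sodium perborate, [Na+].[O-]OB=O
Why: Copper-catalysed conjugate borylation (syn addition of L–Cu–Bpin, then protonation) of the C13=C14–C15=O enone places boron on C13 on the face chosen by the chiral bisphosphine, and perborate oxidation replaces boron by oxygen with retention; the β-ketoester is parked as its sodium enolate, which also makes the allyl ester a poor leaving group toward the copper boryl.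

Step 8
Reactants: 19 C13 β-hydroxy ketone
Product: 20 C13 triethylsilyl ether
Conditions: Et3SiCl, imidazole, DMAP (cat.), DMF, 0 °C → rt; aq. citric acid wash
Reagents that add atoms: chlorotriethylsilane, CC[Si](Cl)(CC)CC
Why: Standard silylation of the secondary alcohol, whose bulky equatorial silyloxy group also locks the ring-A chair (C4 axial, C6 equatorial) for the next step and blocks β-elimination.

Step 9
Reactants: 20 C13 triethylsilyl ether
Product: 21 C15 tertiary alcohol (C15–OH cis to C13–O; C16 methyl on the face of H7)
Conditions: Me3Al (6 equiv), toluene, −40 → 0 °C; aq. KNaC4H4O6 work-up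
Reagents that add atoms: trimethylaluminium, C[Al](C)C
Why: Excess Me3Al in a hydrocarbon solvent adds to cyclohexanones by axial methyl delivery (two-aluminium pathway), giving the equatorial tertiary alcohol and so setting C15 with its oxygen cis to C13–O, while the β-ketoester is protected in the flask as its aluminium enolate.

Step 10
Reactants: 21 C15 tertiary alcohol; 22 3-[(4-methoxybenzyl)oxy]propanal
Product: 23 C4 aldol adduct (mixture at C3 and C4; drawn as the C5 enol)
Conditions: LiN(i-Pr)2 (3.3 equiv), THF, −78 → −20 °C; 22, −78 °C; AcOH/THF quench at −78 °C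
Reagents that add atoms: none
Why: Huckin–Weiler dianion aldol, in which the third equivalent of base (after the alkoxide and the C6 enolate) removes a C4 hydrogen and this γ-carbanion, the most nucleophilic site, adds to the aldehyde to form C3–C4; the two new centres are uncontrolled and need not be, since both become trigonal in step 20.

Step 11
Reactants: 23 C4 aldol adduct
Product: 24 C3 triethylsilyl ether
Conditions: Et3SiCl, imidazole, DMF, 0 °C; aq. citric acid wash
Reagents that add atoms: chlorotriethylsilane, CC[Si](Cl)(CC)CC
Why: Chemoselective silylation of the secondary C3 carbinol beside the tertiary C15 alcohol protects the aldol against retro-aldol cleavage and against dehydration under the later Mitsunobu conditions.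

Step 12
Reactants: 24 C3 triethylsilyl ether
Product: 25 C5 ketone (ester removed)
Conditions: Pd(PPh3)4 (5 mol %), morpholine (3 equiv), THF, rt
Reagents that add atoms: none
Why: Tsuji deallylation–decarboxylation, in which zerovalent palladium ionises the allyl ester, morpholine captures the allyl group and the β-keto acid loses CO2 at room temperature with protonation at C6, so the C3 silyloxy group is not eliminated and the unactivated C12 allyl group is untouched.

Step 13
Reactants: 25 C5 ketone
Product: 27 C9 primary alcohol, via C9 pinacol boronate 26 (not isolated)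
Conditions: RhCl(PPh3)3 (5 mol %), pinacolborane (3 equiv), CH2Cl2, rt; then NaBO3·4H2O, THF/H2O, rt
Reagents that add atoms: sodium perborate, [Na+].[O-]OB=O
Why: Rhodium-catalysed hydroboration is selective for the terminal alkene over the hindered C5 ketone (Männig–Nöth chemoselectivity) and gives the linear boronate, which is oxidised with retention to the primary alcohol.

Step 14
Reactants: 27 C9 primary alcohol; 28 2-nitrobenzenesulfonamide
Product: 29 C9 N-(2-nitrobenzenesulfonyl)amine
Conditions: PPh3, DIAD, 28 (4 equiv), THF, 0 °C → rt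
Reagents that add atoms: none
Why: Mitsunobu N-alkylation of the acidic primary sulfonamide, used in excess to suppress double alkylation, occurs only at the primary C9 alcohol because the tertiary C15 alcohol is inert.

Step 15
Reactants: 29 C9 N-(2-nitrobenzenesulfonyl)amine
Product: 30 C1 primary alcohol
Conditions: DDQ, CH2Cl2/pH 7 buffer, 0 °C
Reagents that add atoms: none
Why: Oxidative cleavage of the 4-methoxybenzyl ether frees the C1 alcohol and leaves the silyl ethers, the sulfonamide and the ketone intact.

Step 16
Reactants: 30 C1 primary alcohol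
Product: 31 N-(2-nitrobenzenesulfonyl)azonane
Conditions: PPh3, DIAD, toluene/THF, 0.003 M, slow addition, rt
Reagents that add atoms: none
Why: Intramolecular Fukuyama–Mitsunobu alkylation of the sulfonamide under high dilution closes ring C by N–C1 bond formation, a mode of azonane closure established for fawcettimine-type frameworks, with the quaternary C12 and the ring-B anchor restricting the chain conformations.

Step 17
Reactants: 31 N-(2-nitrobenzenesulfonyl)azonane
Product: 32 secondary amine (azonane N–H)
Conditions: PhSH, K2CO3, MeCN, rt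
Reagents that add atoms: none
Why: Fukuyama deprotection, in which the thiolate adds to the nitroarene (Meisenheimer complex) and releases the amine with loss of SO2.

Step 18
Reactants: 32 secondary amine
Product: 33 N-methyl azonane bis(triethylsilyl) ether
Conditions: aq. CH2O (10 equiv), NaBH(OAc)3, AcOH, ClCH2CH2Cl, rt
Reagents that add atoms: formaldehyde, C=O
Why: Reductive amination with formaldehyde methylates the amine; NaBH(OAc)3 does not reduce the hindered C5 ketone and the excess of formaldehyde outruns transannular iminium formation.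

Step 19
Reactants: 33 N-methyl azonane bis(triethylsilyl) ether
Product: 34 triol (C3, C13 and C15 hydroxyls free)
Conditions: HF·pyridine, pyridine/THF, 0 °C → rt
Reagents that add atoms: none
Why: Fluoride cleavage of both triethylsilyl ethers under non-basic conditions avoids retro-aldol opening at the C3 carbinol.

Step 20
Reactants: 34 triol
Product: 36 CNP0386920.1, via triacetate 35 (not isolated)
Conditions: Ac2O, Et3N, DMAP, CH2Cl2, rt → 40 °C; then DBU, rt
Reagents that add atoms: acetic anhydride, CC(=O)OC(C)=O
Why: Steglich acetylation esterifies the secondary C13, tertiary C15 and C3 hydroxyls, and DBU then expels the C3 acetate by E1cB elimination through the C5 enolate; because C3=C4 forms inside the nine-membered ring, only the ring-cis (E) enone can arise.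

**Compound list**

1 | pent-4-enal | C=CCCC=O | starting material
2 | tert-butyl bromoacetate | BrCC(=O)OC(C)(C)C | starting material
3 | N-cyclohexyl pent-4-en-1-imine (not isolated) | C=CCCC=NC1CCCCC1 | intermediate
4 | tert-butyl 3-[(cyclohexylimino)methyl]hex-5-enoate (not isolated) | C=CCC(C=NC1CCCCC1)CC(=O)OC(C)(C)C | intermediate
5 | tert-butyl 3-formylhex-5-enoate (racemic) | C=CCC(C=O)CC(=O)OC(C)(C)C | intermediate
6 | methyl vinyl ketone | CC(=O)C=C | starting material
7 | tert-butyl 3-(pyrrolidin-1-ylmethylidene)hex-5-enoate (not isolated) | C=CCC(=CN1CCCC1)CC(=O)OC(C)(C)C | intermediate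
8 | tert-butyl 3-allyl-3-formyl-6-oxoheptanoate (not isolated) | C=CCC(C=O)(CCC(C)=O)CC(=O)OC(C)(C)C | intermediate
9 | tert-butyl 2-(1-allyl-4-oxocyclohex-2-en-1-yl)acetate (racemic) | C=CCC1(CC(=O)OC(C)(C)C)C=CC(=O)CC1 | intermediate
10 | 2-(1-allyl-4-oxocyclohex-2-en-1-yl)acetic acid (racemic) | C=CCC1(CC(=O)O)C=CC(=O)CC1 | intermediate
11 | Meldrum's acid (2,2-dimethyl-1,3-dioxane-4,6-dione) | CC1(C)OC(=O)CC(=O)O1 | starting material
12 | allyl alcohol | C=CCO | starting material
13 | acyl Meldrum's acid of 10, enol form (not isolated) | C=CCC1(CC(O)=C2C(=O)OC(C)(C)OC2=O)C=CC(=O)CC1 | intermediate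
14 | allyl 4-(1-allyl-4-oxocyclohex-2-en-1-yl)-3-oxobutanoate (racemic) | C=CCOC(=O)CC(=O)CC1(CC=C)C=CC(=O)CC1 | intermediate
15 | bis(trimethylsilyl) enol ether of 14 (not isolated) | C=CCOC(=O)C=C(O[Si](C)(C)C)CC1(CC=C)C=CC(O[Si](C)(C)C)=CC1 | intermediate
16 | allyl 4-(1-allyl-4-oxocyclohexa-2,5-dien-1-yl)-3-oxobutanoate (achiral; key-step precursor) | C=CCOC(=O)CC(=O)CC1(CC=C)C=CC(=O)C=C1 | intermediate
17 | cis-fused bicyclic enone β-keto allyl ester (key-step product; C7–H and C12 allyl syn; drawn as the C5 enol) | C1=CC(=O)C[C@H]2C(C(=O)OCC=C)=C(O)C[C@@]12CC=C | intermediate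
18 | C13 pinacol boronate of 17 (boron on the ring-B face; not isolated) | CC3(C)OB(OC3(C)C)[C@H]1CC(=O)C[C@H]2C(C(=O)OCC=C)=C(O)C[C@]21CC=C | intermediate
19 | C13 β-hydroxy C15 ketone (C13–OH syn to ring B, anti to allyl) | O[C@H]1CC(=O)C[C@H]2C(C(=O)OCC=C)=C(O)C[C@]21CC=C | intermediate
20 | C13 triethylsilyl ether of 19 | CC[Si](CC)(CC)O[C@H]1CC(=O)C[C@H]2C(C(=O)OCC=C)=C(O)C[C@]21CC=C | intermediate
21 | C15 tertiary alcohol (C15–OH cis to C13–OSiEt3; C16 methyl on the H7 face) | CC[Si](CC)(CC)O[C@H]1C[C@@](C)(O)C[C@H]2C(C(=O)OCC=C)=C(O)C[C@]21CC=C | intermediate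
22 | 3-[(4-methoxybenzyl)oxy]propanal | O=CCCOCc1ccc(OC)cc1 | starting material
23 | C4 aldol adduct (C3 carbinol; mixture at C3 and C4) | CC[Si](CC)(CC)O[C@H]1C[C@@](C)(O)C[C@H]2C(C(=O)OCC=C)=C(O)C(C(O)CCOCc3ccc(OC)cc3)[C@]21CC=C | intermediate
24 | C3 triethylsilyl ether of 23 | CC[Si](CC)(CC)O[C@H]1C[C@@](C)(O)C[C@H]2C(C(=O)OCC=C)=C(O)C(C(O[Si](CC)(CC)CC)CCOCc3ccc(OC)cc3)[C@]21CC=C | intermediate
25 | C5 ketone after decarboxylation (C12 allyl retained) | CC[Si](CC)(CC)O[C@H]1C[C@@](C)(O)C[C@H]2CC(=O)C(C(O[Si](CC)(CC)CC)CCOCc3ccc(OC)cc3)[C@]21CC=C | intermediate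
26 | C9 pinacol boronate of 25 (not isolated) | CC[Si](CC)(CC)O[C@H]1C[C@@](C)(O)C[C@H]2CC(=O)C(C(O[Si](CC)(CC)CC)CCOCc3ccc(OC)cc3)[C@]21CCCB4OC(C)(C)C(C)(C)O4 | intermediate
27 | C9 primary alcohol | CC[Si](CC)(CC)O[C@H]1C[C@@](C)(O)C[C@H]2CC(=O)C(C(O[Si](CC)(CC)CC)CCOCc3ccc(OC)cc3)[C@]21CCCO | intermediate
28 | 2-nitrobenzenesulfonamide | NS(=O)(=O)c1ccccc1[N+](=O)[O-] | starting material
29 | C9 N-(2-nitrobenzenesulfonyl)amine | CC[Si](CC)(CC)O[C@H]1C[C@@](C)(O)C[C@H]2CC(=O)C(C(O[Si](CC)(CC)CC)CCOCc3ccc(OC)cc3)[C@]21CCCNS(=O)(=O)c4ccccc4[N+](=O)[O-] | intermediate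
30 | C1 primary alcohol | CC[Si](CC)(CC)O[C@H]1C[C@@](C)(O)C[C@H]2CC(=O)C(C(O[Si](CC)(CC)CC)CCO)[C@]21CCCNS(=O)(=O)c3ccccc3[N+](=O)[O-] | intermediate
31 | N-(2-nitrobenzenesulfonyl)azonane (ring C closed; C3 and C4 still mixtures) | CC[Si](CC)(CC)O[C@H]1C[C@@](C)(O)C[C@H]2CC(=O)C3C(O[Si](CC)(CC)CC)CCN(S(=O)(=O)c4ccccc4[N+](=O)[O-])CCC[C@@]321 | intermediate
32 | secondary amine (azonane N–H) | CC[Si](CC)(CC)O[C@H]1C[C@@](C)(O)C[C@H]2CC(=O)C3C(O[Si](CC)(CC)CC)CCNCCC[C@@]321 | intermediate
33 | N-methyl azonane bis(triethylsilyl) ether | CC[Si](CC)(CC)O[C@H]1C[C@@](C)(O)C[C@H]2CC(=O)C3C(O[Si](CC)(CC)CC)CCN(C)CCC[C@@]321 | intermediate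
34 | triol (C3, C13, C15 hydroxyls) | O[C@H]1C[C@@](C)(O)C[C@H]2CC(=O)C3C(O)CCN(C)CCC[C@@]321 | intermediate
35 | triacetate of 34 (not isolated) | CC(=O)O[C@H]1C[C@@](C)(OC(C)=O)C[C@H]2CC(=O)C3C(OC(C)=O)CCN(C)CCC[C@@]321 | intermediate
36 | CNP0386920.1, (7S,12S,13S,15S) in the numbering above, C3=C4 of E geometry | CC(=O)O[C@H]1C[C@@](C)(OC(C)=O)C[C@H]2CC(=O)/C3=C/CCN(C)CCC[C@@]321 | target

**Step count**

Total: 20 steps. Longest linear sequence: 20 steps from pent-4-enal (1); all other building blocks are commercial.

**Steps most likely to fail**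

1. Step 7 (borylation at C13). The cis-fused enone is expected to prefer attack at C13 from the convex face, syn to the allyl group, so the ligand has to override the substrate; poor facial selectivity or delivery to the wrong face may result. The fallback sets out from 17 and comes back at 21, replacing steps 7 to 9 by hydroxyl-directed chemistry. After deprotonation of the β-ketoester with NaH, MeLi/CeCl3 adds to the C15 carbonyl from the convex face to give the tertiary allylic alcohol F1. VO(acac)2 with t-BuOOH then epoxidises C13=C14 syn to that hydroxyl to give the epoxy alcohol F2. Cp2TiCl (trivalent titanium, made from Cp2TiCl2 and zinc dust) with 1,4-cyclohexadiene opens the epoxide reductively at C14 to the cis-1,3-diol F3. Et3SiCl/imidazole silylates only the secondary C13 hydroxyl to return 21.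

2. Step 10 (dianion aldol at C4). Removal of the neopentyl C4 hydrogen may be slow, the allyl ester dianion may undergo Carroll rearrangement if warmed, and the aldolate may revert. The fallback sets out from 21 and comes back at 23. Me3SiCl/Et3N followed by LiN(i-Pr)2/Me3SiCl gives the tris(trimethylsilyl) 1,3-bis(silyloxy)diene F4; deprotonating the neutral silyl enol ether at C4 is easier than forming the dianion. A BF3·OEt2-mediated vinylogous Mukaiyama aldol addition of F4 to aldehyde 22 at −78 °C, with dilute acid work-up, returns 23.

3. Step 16 (nine-membered ring closure). Oligomerisation or slow closure of the medium ring may dominate under the redox-condensation conditions. The fallback sets out from 30 and comes back at 31 by changing the ring closure to an anionic displacement. I2/PPh3/imidazole converts the C1 alcohol into the primary iodide F5, and Cs2CO3 in MeCN at high dilution closes the ring by SN2 attack of the caesium sulfonamide.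

**Further compounds**

F1 | step 7 | C15 tertiary allylic alcohol from 1,2-methyl addition to 17 | C1=C[C@@](C)(O)C[C@H]2C(C(=O)OCC=C)=C(O)C[C@]21CC=C
F2 | step 7 | C13,C14 epoxy alcohol, epoxide syn to the C15 hydroxyl | O3[C@H]1[C@@H]3[C@@](C)(O)C[C@H]2C(C(=O)OCC=C)=C(O)C[C@]21CC=C
F3 | step 7 | cis-1,3-diol (C13 and C15 hydroxyls free) | O[C@H]1C[C@@](C)(O)C[C@H]2C(C(=O)OCC=C)=C(O)C[C@]21CC=C
F4 | step 10 | tris(trimethylsilyl) 1,3-bis(silyloxy)diene of 21 | CC[Si](CC)(CC)O[C@H]1C[C@@](C)(O[Si](C)(C)C)C[C@H]2C(=C(OCC=C)O[Si](C)(C)C)C(O[Si](C)(C)C)=C[C@]21CC=C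
F5 | step 16 | C1 primary iodide of 30 | CC[Si](CC)(CC)O[C@H]1C[C@@](C)(O)C[C@H]2CC(=O)C(C(O[Si](CC)(CC)CC)CCI)[C@]21CCCNS(=O)(=O)c3ccccc3[N+](=O)[O-]
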